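**Retrosynthetic overview**
- Target ⇒ selective C12‑O angeloylation of a 6,12‑diol ⇒ anti‑Markovnikov hydration of the isopropenyl group of a 6β‑hydroxy‑8α‑angeloyloxy germacratriene.
- The ten‑membered ring (the only ring of the target) is closed at C6–C7 by a Lewis‑acid carbonyl‑ene reaction of acyclic (2E,6Z,9S)‑9‑angeloyloxyfarnesal. The aldehyde carbon (farnesyl C1) is the electrophile and the distal olefin the nucleophile; hydrogen loss from a terminal methyl gives the isopropenyl group, as in the FPP → germacrene A closure. C6 and C7 are set here under control of C8.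
- The farnesal ⇒ B‑alkyl Suzuki union (C3–C4) of a dienyl angelate with (E)‑3‑iodobut‑2‑en‑1‑ol, then allylic oxidation.
- The dienol ⇒ DIBAL/Wittig opening of a 4‑methyl‑5,6‑dihydropyran‑2‑one. This temporary lactone ring locks the Z olefin, and its C8 stereocentre comes from a catalytic asymmetric vinylogous aldol of prenal with a senecioate dienolate.
- Both angelates come from one batch of the angelic 2,4,6‑trichlorobenzoic mixed anhydride, made once and used at C8‑O and at C12‑O.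

Assumptions: positions use germacrane numbering (C6 carbinol, C7 ring CH bearing the side chain, C8 acyloxy carbon, C11 side‑chain CH, C12 CH2O). In step 2 the Tol‑BINAP antipode that gives the (6S)‑lactone is meant (written as S; the sense must be confirmed). Cp rings of zirconium species are drawn η1 or as ions in SMILES.

**Step 1**
Reactants: 1 methyl 3‑methylbut‑2‑enoate
Product: 2 1‑methoxy‑3‑methyl‑1‑(trimethylsilyloxy)buta‑1,3‑diene
Conditions: LDA, THF, −78 °C; TMSCl, −78 °C → rt; distil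
Reagents that add atoms: chlorotrimethylsilane, C[Si](C)(C)Cl
Why: LDA removes a γ‑proton of the senecioate to give the extended dienolate, which TMSCl traps on oxygen (silyl dienolate formation); no stereocentre is formed.

**Step 2**
Reactants: 2 1‑methoxy‑3‑methyl‑1‑(trimethylsilyloxy)buta‑1,3‑diene; 3 3‑methylbut‑2‑enal (prenal)
Product: 4 (6S)‑4‑methyl‑6‑(2‑methylprop‑1‑en‑1‑yl)‑5,6‑dihydro‑2H‑pyran‑2‑one
Conditions: Cu(OTf)2 (10 mol %), (S)‑Tol‑BINAP (11 mol %), Bu4N Ph3SiF2 (20 mol %), THF, rt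
Reagents that add atoms: none
Why: Catalytic asymmetric vinylogous Mukaiyama aldol (copper dienolate, CuF·Tol‑BINAP) adds the γ‑carbon 1,2 to the enal and the (Z)‑aldolate lactonises in situ, so the catalyst sets C8 (S) and the ring fixes the future C1(10) olefin as Z.

**Step 3**
Reactants: 4 (6S)‑4‑methyl‑6‑(2‑methylprop‑1‑en‑1‑yl)‑5,6‑dihydro‑2H‑pyran‑2‑one
Product: 6 (4S,6Z)‑2,6‑dimethylnona‑2,6,8‑trien‑4‑ol, via lactol 5 (not isolated)
Conditions: DIBAL‑H (1.1 equiv), CH2Cl2, −78 °C; then Ph3P=CH2 (from Ph3PCH3Br, KHMDS; 3.5 equiv), THF, −78 °C → rt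
Reagents that add atoms: methyltriphenylphosphonium bromide, C[P+](c1ccccc1)(c1ccccc1)c1ccccc1.[Br-]
Why: DIBAL‑H stops at the aluminium lactolate, whose ring‑opened (Z)‑hydroxy enal undergoes Wittig methylenation in the same flask; C8 is untouched and the trisubstituted olefin keeps its Z geometry.

**Step 4**
Reactants: 7 angelic acid [(2Z)‑2‑methylbut‑2‑enoic acid]
Product: 8 (2Z)‑2‑methylbut‑2‑enoic 2,4,6‑trichlorobenzoic anhydride
Conditions: 2,4,6‑Cl3C6H2COCl (1.0 equiv), Et3N (1.05 equiv), PhMe, 0 °C → rt, 2 h; filter off Et3N·HCl under Ar; one batch sized for steps 5 and 11, kept as a titrated PhMe solution at −20 °C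
Reagents that add atoms: 2,4,6‑trichlorobenzoyl chloride, O=C(Cl)c1c(Cl)cc(Cl)cc1Cl
Why: The triethylammonium angelate is acylated by the hindered aroyl chloride (Yamaguchi mixed‑anhydride formation); with no nucleophilic catalyst present the Z olefin does not isomerise, and no stereocentre is formed.

**Step 5**
Reactants: 6 (4S,6Z)‑2,6‑dimethylnona‑2,6,8‑trien‑4‑ol; 8 (2Z)‑2‑methylbut‑2‑enoic 2,4,6‑trichlorobenzoic anhydride
Product: 9 (4S,6Z)‑2,6‑dimethylnona‑2,6,8‑trien‑4‑yl (2Z)‑2‑methylbut‑2‑enoate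
Conditions: 8 (1.5 equiv, PhMe solution), Et3N (1.5 equiv), PhMe, 75 °C (no DMAP)
Reagents that add atoms: none
Why: Yamaguchi‑type esterification without a nucleophilic catalyst: the alcohol attacks the less hindered angeloyl carbonyl of the mixed anhydride, angelate → tiglate isomerisation is avoided, the liberated aroic acid is held as its triethylammonium salt, and O‑acylation retains the C8 configuration.

**Step 6**
Reactants: 10 but‑2‑yn‑1‑ol
Product: 12 (2E)‑3‑iodobut‑2‑en‑1‑ol, via alkenylzirconocene 11 (not isolated)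
Conditions: Cp2Zr(H)Cl (2.3 equiv), THF, 0 °C → rt; then I2, 0 °C
Reagents that add atoms: iodine, II
Why: Syn‑hydrozirconation (Schwartz reagent) of the in‑situ zirconium alkoxide places Zr on the methyl‑bearing carbon remote from the bulky O–Zr group, and iododezirconation with retention gives the E‑iodide.

**Step 7**
Reactants: 9 (4S,6Z)‑2,6‑dimethylnona‑2,6,8‑trien‑4‑yl (2Z)‑2‑methylbut‑2‑enoate; 12 (2E)‑3‑iodobut‑2‑en‑1‑ol
Product: 14 (4S,6Z,10E)‑12‑hydroxy‑2,6,10‑trimethyldodeca‑2,6,10‑trien‑4‑yl (2Z)‑2‑methylbut‑2‑enoate, via B‑alkyl‑9‑BBN 13 (not isolated)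
Conditions: 9‑BBN‑H (1.1 equiv), THF, 0 °C → rt; then 12, Pd(dppf)Cl2 (5 mol %), AsPh3, Cs2CO3, DMF–THF–H2O, rt
Reagents that add atoms: none
Why: 9‑BBN hydroborates only the monosubstituted terminus of the 4,4‑disubstituted 1,3‑diene (anti‑Markovnikov), and the B‑alkyl Suzuki–Miyaura coupling joins C3 to C4 with retention of the iodide geometry, fixing the 4E olefin; no stereocentre is touched.

**Step 8**
Reactants: 14 (4S,6Z,10E)‑12‑hydroxy‑2,6,10‑trimethyldodeca‑2,6,10‑trien‑4‑yl (2Z)‑2‑methylbut‑2‑enoate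
Product: 15 (4S,6Z,10E)‑2,6,10‑trimethyl‑12‑oxododeca‑2,6,10‑trien‑4‑yl (2Z)‑2‑methylbut‑2‑enoate [(2E,6Z,9S)‑9‑angeloyloxyfarnesal]
Conditions: MnO2 (20 equiv), CH2Cl2, rt
Reagents that add atoms: none
Why: MnO2 oxidises only the primary allylic alcohol to the (E)‑enal, without olefin isomerisation.

**Step 9**
Reactants: 15 (4S,6Z,10E)‑2,6,10‑trimethyl‑12‑oxododeca‑2,6,10‑trien‑4‑yl (2Z)‑2‑methylbut‑2‑enoate
Product: 16 (1S,3Z,7E,9S,10S)‑9‑hydroxy‑3,7‑dimethyl‑10‑(prop‑1‑en‑2‑yl)cyclodeca‑3,7‑dien‑1‑yl (2Z)‑2‑methylbut‑2‑enoate [8α‑angeloyloxy‑(1(10)Z,4E)‑germacra‑1(10),4,11(13)‑trien‑6β‑ol, 7αH]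
Conditions: Me2AlCl (2.5 equiv), CH2Cl2, −78 → −30 °C, slow addition of 15 (final 1 mM); aq. Rochelle salt
Reagents that add atoms: none
Why: Proposed new method: Me2AlCl activates the enal carbonyl and the distal trisubstituted olefin attacks through C7 with concerted transfer of an allylic methyl hydrogen to oxygen (type‑I carbonyl‑ene), the 4E olefin excluding six‑ or seven‑membered closure onto C1/C10; the closest known reactions are Lewis‑acid ene macrocyclisations of ynals onto terminal isopropylidene groups (14‑membered rings), Me2AlCl ene reactions of aldehydes with trisubstituted alkenes and the citral → isopiperitenol enal‑ene; C7 is set by A(1,3) strain (C8–H eclipses the alkene, the tethered aldehyde adds on the C9 face anti to the angelate, 7S) and C6 by a chair‑like ene transition state with O6 gauche to C11, the C5 arm pseudo‑equatorial and hydrogen taken from the methyl cis to C8 (6S, O6 cis to the isopropenyl group).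

**Step 10**
Reactants: 16 (1S,3Z,7E,9S,10S)‑9‑hydroxy‑3,7‑dimethyl‑10‑(prop‑1‑en‑2‑yl)cyclodeca‑3,7‑dien‑1‑yl (2Z)‑2‑methylbut‑2‑enoate
Product: 18 (1S,3Z,7E,9S,10S)‑9‑hydroxy‑10‑[(2S)‑1‑hydroxypropan‑2‑yl]‑3,7‑dimethylcyclodeca‑3,7‑dien‑1‑yl (2Z)‑2‑methylbut‑2‑enoate, via C12‑borane 17 (not isolated)
Conditions: 9‑BBN‑H (1.3 equiv), THF, 0 °C → rt; then NaBO3·4H2O, THF–H2O, rt
Reagents that add atoms: sodium perborate (used as tetrahydrate), [Na+].[Na+].O[B-]1(O)OO[B-](O)(O)OO1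
Why: 9‑BBN hydroborates the 1,1‑disubstituted isopropenyl group far faster than the trisubstituted ring olefins or the angelate (boron at C12), and under substrate control hydrogen is expected to reach C11 on the face next to the small free 6β‑OH, anti to the C8 arm carrying the angelate, with C12 turned toward H7 (11S; the epimer is separable), before perborate oxidises C–B with retention.

**Step 11**
Reactants: 18 (1S,3Z,7E,9S,10S)‑9‑hydroxy‑10‑[(2S)‑1‑hydroxypropan‑2‑yl]‑3,7‑dimethylcyclodeca‑3,7‑dien‑1‑yl (2Z)‑2‑methylbut‑2‑enoate; 8 (2Z)‑2‑methylbut‑2‑enoic 2,4,6‑trichlorobenzoic anhydride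
Product: 19 (2S)‑2‑[(1S,2S,3E,7Z,10S)‑2‑hydroxy‑4,8‑dimethyl‑10‑{[(2Z)‑2‑methylbut‑2‑enoyl]oxy}cyclodeca‑3,7‑dien‑1‑yl]propyl (2Z)‑2‑methylbut‑2‑enoate
Conditions: 8 (1.2 equiv, PhMe solution from step 4), Et3N (1.5 equiv), PhMe, 50 °C (no DMAP)
Reagents that add atoms: none
Why: The primary C12 hydroxyl is acylated much faster than the hindered secondary allylic C6 hydroxyl by the mixed anhydride (Yamaguchi esterification), giving the 8,12‑diangelate without angelate isomerisation and without touching any stereocentre; Et3N keeps the acid‑sensitive germacradiene away from free aroic acid.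

**Compound list**
1 | methyl 3‑methylbut‑2‑enoate | CC(C)=CC(=O)OC | starting material
2 | 1‑methoxy‑3‑methyl‑1‑(trimethylsilyloxy)buta‑1,3‑diene (ketene‑acetal geometry undefined, used as the mixture) | CC(=C)C=C(OC)O[Si](C)(C)C | intermediate
3 | 3‑methylbut‑2‑enal (prenal) | CC(C)=CC=O | starting material
4 | (6S)‑4‑methyl‑6‑(2‑methylprop‑1‑en‑1‑yl)‑5,6‑dihydro‑2H‑pyran‑2‑one | CC(C)=C[C@@H]1CC(C)=CC(=O)O1 | intermediate
5 | (6S)‑4‑methyl‑6‑(2‑methylprop‑1‑en‑1‑yl)‑5,6‑dihydro‑2H‑pyran‑2‑ol (lactol, anomer mixture, present as its aluminium lactolate) | CC(C)=C[C@@H]1CC(C)=CC(O)O1 | intermediate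
6 | (4S,6Z)‑2,6‑dimethylnona‑2,6,8‑trien‑4‑ol | CC(C)=C[C@@H](O)C/C(C)=C\C=C | intermediate
7 | angelic acid, (2Z)‑2‑methylbut‑2‑enoic acid | C/C=C(/C)C(=O)O | starting material
8 | (2Z)‑2‑methylbut‑2‑enoic 2,4,6‑trichlorobenzoic anhydride (kept as a toluene solution) | C/C=C(/C)C(=O)OC(=O)c1c(Cl)cc(Cl)cc1Cl | intermediate
9 | (4S,6Z)‑2,6‑dimethylnona‑2,6,8‑trien‑4‑yl (2Z)‑2‑methylbut‑2‑enoate | CC(C)=C[C@@H](OC(=O)/C(C)=C\C)C/C(C)=C\C=C | intermediate
10 | but‑2‑yn‑1‑ol | CC#CCO | starting material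
11 | (E)‑3‑(chlorozirconocenyl)but‑2‑en‑1‑yl chlorozirconocenyl ether (Zr trans to CH2O) | C/C(=C\CO[Zr](Cl)(C1C=CC=C1)C1C=CC=C1)[Zr](Cl)(C1C=CC=C1)C1C=CC=C1 | intermediate
12 | (2E)‑3‑iodobut‑2‑en‑1‑ol | C/C(I)=C\CO | intermediate
13 | (4S,6Z)‑9‑(9‑borabicyclo[3.3.1]nonan‑9‑yl)‑2,6‑dimethylnona‑2,6‑dien‑4‑yl (2Z)‑2‑methylbut‑2‑enoate | CC(C)=C[C@@H](OC(=O)/C(C)=C\C)C/C(C)=C\CCB1C2CCCC1CCC2 | intermediate
14 | (4S,6Z,10E)‑12‑hydroxy‑2,6,10‑trimethyldodeca‑2,6,10‑trien‑4‑yl (2Z)‑2‑methylbut‑2‑enoate | CC(C)=C[C@@H](OC(=O)/C(C)=C\C)C/C(C)=C\CC/C(C)=C/CO | intermediate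
15 | (4S,6Z,10E)‑2,6,10‑trimethyl‑12‑oxododeca‑2,6,10‑trien‑4‑yl (2Z)‑2‑methylbut‑2‑enoate | CC(C)=C[C@@H](OC(=O)/C(C)=C\C)C/C(C)=C\CC/C(C)=C/C=O | intermediate
16 | (1S,3Z,7E,9S,10S)‑9‑hydroxy‑3,7‑dimethyl‑10‑(prop‑1‑en‑2‑yl)cyclodeca‑3,7‑dien‑1‑yl (2Z)‑2‑methylbut‑2‑enoate | CC(=C)[C@@H]1[C@@H](OC(=O)/C(C)=C\C)C/C(C)=C\CC/C(C)=C/[C@@H]1O | intermediate
17 | C12‑(9‑BBN) borane of 16 (C11 configured as in 18) | C[C@H](CB1C2CCCC1CCC2)[C@@H]1[C@@H](OC(=O)/C(C)=C\C)C/C(C)=C\CC/C(C)=C/[C@@H]1O | intermediate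
18 | (1S,3Z,7E,9S,10S)‑9‑hydroxy‑10‑[(2S)‑1‑hydroxypropan‑2‑yl]‑3,7‑dimethylcyclodeca‑3,7‑dien‑1‑yl (2Z)‑2‑methylbut‑2‑enoate | OC[C@@H](C)[C@@H]1[C@@H](OC(=O)/C(C)=C\C)C/C(C)=C\CC/C(C)=C/[C@@H]1O | intermediate
19 | (2S)‑2‑[(1S,2S,3E,7Z,10S)‑2‑hydroxy‑4,8‑dimethyl‑10‑{[(2Z)‑2‑methylbut‑2‑enoyl]oxy}cyclodeca‑3,7‑dien‑1‑yl]propyl (2Z)‑2‑methylbut‑2‑enoate; germacrane positions 6S,7S,8S,11S, 1(10)Z,4E | C/C=C(/C)C(=O)OC[C@@H](C)[C@@H]1[C@@H](OC(=O)/C(C)=C\C)C/C(C)=C\CC/C(C)=C/[C@@H]1O | target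

**Count**
Total steps: 11. Longest linear sequence: 9 (steps 1–3, 5 and 7–11); steps 4 and 6 are one‑step side branches.

**Three steps most likely to fail**

Step 9 (ene macrocyclisation). A ten‑membered closure with a weak enophile (enal) onto an olefin deactivated by the allylic angelate is untested. Competing paths are ionisation of the allylic ester, methyl transfer from aluminium, E→Z isomerisation of the enal followed by six‑ring ene closure, and transannular cyclisation of the product. The C6 configuration is the least secure prediction. The fallback sets out from 15 and comes back at 16. Pinnick oxidation gives (2E,6Z,9S)‑9‑angeloyloxy‑3,7,11‑trimethyldodeca‑2,6,10‑trienoic acid F1, and oxalyl chloride with catalytic DMF gives the corresponding acid chloride F2. SnCl4 (CH2Cl2, −78 °C, high dilution) then closes the same C6–C7 bond by acylium–olefin cyclisation with chloride capture at C11, giving 8α‑angeloyloxy‑11‑chloro‑(1(10)Z,4E)‑germacra‑1(10),4‑dien‑6‑one F3. This is a stronger electrophile of the kind known to close polyprenoid acid chlorides to macrocyclic ketones. Me‑CBS (antipode chosen for the drawn C6 configuration) with catecholborane at −78 °C reduces the ketone under reagent control to 8α‑angeloyloxy‑11‑chloro‑(1(10)Z,4E)‑germacra‑1(10),4‑dien‑6β‑ol F4, which decouples C6 from the ring closure. Li2CO3/LiBr in DMF (no alkoxide, to avoid Grob fragmentation) eliminates HCl toward the methyl group to give 16.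

Step 10 (hydroboration, C11). The 1,2‑induction from C7, flanked by two oxygenated carbons, may be low or reversed; chemoselectivity is not the concern. The fallback sets out from 16 and comes back at 18. 1,1,3,3‑Tetramethyldisilazane converts the 6β‑OH into the dimethylsilyl ether F5. Karstedt's catalyst then effects intramolecular 6‑endo hydrosilylation of the isopropenyl group to the cis‑fused 1,2‑oxasilinane F6; Si–H is delivered to C12/C11 from the O6 side through a chair with the C11 methyl equatorial. Tamao–Fleming oxidation (H2O2, KF, KHCO3, THF–MeOH) gives 18.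

Step 2 (asymmetric vinylogous aldol). With an enal electrophile the ee may be only 80–90 %, some open‑chain (E)‑adduct may form, and the sense of induction is assumed. The fallback sets out from 3 and comes back at 4. Brown methallylation of 3 with (−)‑Ipc2B(2‑methylallyl) (−78 °C; then NaBO3) gives (4S)‑2,6‑dimethylhepta‑1,5‑dien‑4‑ol F7, with the same facial sense as benzaldehyde → (S)‑1‑phenylbut‑3‑en‑1‑ol. Acryloyl chloride/Et3N gives (4S)‑2,6‑dimethylhepta‑1,5‑dien‑4‑yl acrylate F8, and ring‑closing metathesis (Grubbs II, CH2Cl2, 40 °C) onto the 1,1‑disubstituted olefin gives 4.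

**Further compounds**
F1 | step 9 | (2E,6Z,9S)‑3,7,11‑trimethyl‑9‑{[(2Z)‑2‑methylbut‑2‑enoyl]oxy}dodeca‑2,6,10‑trienoic acid | CC(C)=C[C@@H](OC(=O)/C(C)=C\C)C/C(C)=C\CC/C(C)=C/C(=O)O
F2 | step 9 | (2E,6Z,9S)‑3,7,11‑trimethyl‑9‑{[(2Z)‑2‑methylbut‑2‑enoyl]oxy}dodeca‑2,6,10‑trienoyl chloride | CC(C)=C[C@@H](OC(=O)/C(C)=C\C)C/C(C)=C\CC/C(C)=C/C(Cl)=O
F3 | step 9 | 8α‑angeloyloxy‑11‑chloro‑(1(10)Z,4E)‑germacra‑1(10),4‑dien‑6‑one (7αH) | CC(C)(Cl)[C@@H]1[C@@H](OC(=O)/C(C)=C\C)C/C(C)=C\CC/C(C)=C/C1=O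
F4 | step 9 | 8α‑angeloyloxy‑11‑chloro‑(1(10)Z,4E)‑germacra‑1(10),4‑dien‑6β‑ol (7αH) | CC(C)(Cl)[C@@H]1[C@@H](OC(=O)/C(C)=C\C)C/C(C)=C\CC/C(C)=C/[C@@H]1O
F5 | step 10 | 6‑O‑dimethylsilyl ether of 16 | CC(=C)[C@@H]1[C@@H](OC(=O)/C(C)=C\C)C/C(C)=C\CC/C(C)=C/[C@@H]1O[SiH](C)C
F6 | step 10 | cis‑fused 2,2‑dimethyl‑1,2‑oxasilinane bridging O6 and C12 (C11 methyl as in 18) | C[Si]2(C)C[C@@H](C)[C@@H]1[C@@H](OC(=O)/C(C)=C\C)C/C(C)=C\CC/C(C)=C/[C@@H]1O2
F7 | step 2 | (4S)‑2,6‑dimethylhepta‑1,5‑dien‑4‑ol | CC(C)=C[C@@H](O)CC(C)=C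
F8 | step 2 | (4S)‑2,6‑dimethylhepta‑1,5‑dien‑4‑yl prop‑2‑enoate | CC(C)=C[C@@H](OC(=O)C=C)CC(C)=C
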